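The plan rests on disconnecting ring B of the flavone into an alkyne and a diene. Ring B (C1'–C6') is a para-disubstituted benzene joined through C1' to C2 of ring C and oxygenated at C4', so C1'/C2' can be carried as a terminal ethynyl group on C2 of a finished chromone and C3'–C6' delivered, with the C4' oxygen, by 1-methoxy-3-silyloxybutadiene. One operation, a Diels–Alder addition followed by loss of methanol, forms C1'–C6' and C2'–C3' and aromatises ring B. The precursor is 3-benzyloxy-2-ethynyl-5,6,7,8-tetramethoxychromone, assembled from 1,2,3,4-tetramethoxybenzene by two directed metalations, enaminone cyclisation, C2 zincation–iodination and Sonogashira coupling.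

Key step: step 8

Remarks on the chemistry:
- The Weinreb amide of benzyloxyacetic acid used in step 3 is assumed to be purchased; it is otherwise one step from benzyloxyacetyl chloride and N,O-dimethylhydroxylamine hydrochloride.
- The ω-benzyloxy ketone is made by directed metalation and not by Lewis-acid acylation, because alkoxyacetyl chlorides lose carbon monoxide and benzyl ethers are cleaved under Friedel–Crafts promoters.

Step 1
Reactants: 1 1,2,3,4-tetramethoxybenzene
Product: 4 2,3,4,5-tetramethoxyphenol, via aryllithium 2 (not isolated), via lithium aryltrimethoxyborate 3 (not isolated)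
Conditions: n-BuLi, TMEDA, THF, 0 °C → rt; B(OMe)3, −78 °C → rt; 30% H2O2, AcOH, 0 °C → rt
Reagents that add atoms: hydrogen peroxide, OO (the phenol oxygen); n-butyllithium, [Li]CCCC (lithium of 2 and 3 only); trimethyl borate, COB(OC)OC (boron and methoxy groups of 3 only)
Why: Directed ortho-metalation beside a methoxy group (the two ring hydrogens are equivalent, so only one aryllithium can form) followed by borylation and peroxide oxidation, in which the aryl group migrates from boron to oxygen, should give the phenol without touching the methyl ethers; no stereocenter is formed.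

Step 2
Reactants: 4 2,3,4,5-tetramethoxyphenol
Product: 5 1-(methoxymethoxy)-2,3,4,5-tetramethoxybenzene
Conditions: NaH, THF, 0 °C; MOMCl, 0 °C → rt
Reagents that add atoms: chloromethyl methyl ether, COCCl
Why: Williamson-type O-alkylation of the sodium phenoxide installs the methoxymethyl acetal, which protects the phenol and serves as the directing group for the second metalation.

Step 3
Reactants: 5 1-(methoxymethoxy)-2,3,4,5-tetramethoxybenzene; 6 2-(benzyloxy)-N-methoxy-N-methylacetamide
Product: 8 2-(benzyloxy)-1-[2-(methoxymethoxy)-3,4,5,6-tetramethoxyphenyl]ethan-1-one, via aryllithium 7 (not isolated)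
Conditions: n-BuLi, TMEDA, THF, −20 → 0 °C; 6, −78 → 0 °C; aq NH4Cl
Reagents that add atoms: n-butyllithium, [Li]CCCC (lithium of 7 only)
Why: Directed ortho-metalation at the only remaining ring hydrogen, flanked by the OMOM and OMe groups, and Weinreb ketone synthesis, in which the chelated tetrahedral lithium adduct survives until work-up and so prevents double addition, should deliver the ω-benzyloxy ketone without any Lewis acid.

Step 4
Reactants: 8 2-(benzyloxy)-1-[2-(methoxymethoxy)-3,4,5,6-tetramethoxyphenyl]ethan-1-one
Product: 11 3-(benzyloxy)-5,6,7,8-tetramethoxy-4H-chromen-4-one, via MOM enaminone 9 (not isolated), via hydroxyaryl enaminone 10 (not isolated)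
Conditions: DMF-DMA, PhMe, 100 °C; concentrate; 2 M aq HCl, THF, 50 °C
Reagents that add atoms: N,N-dimethylformamide dimethyl acetal, COC(OC)N(C)C (C2 of the chromone; also the dimethylamino group of 9 and 10)
Why: Condensation of the activated methylene with the amide acetal gives the enaminone, and acid then cleaves the MOM acetal so that the freed phenol adds to the enamine carbon and expels dimethylamine (6-endo-trig addition–elimination), the standard enaminone route to 2-unsubstituted chromones.

Step 5
Reactants: 11 3-(benzyloxy)-5,6,7,8-tetramethoxy-4H-chromen-4-one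
Product: 13 3-(benzyloxy)-2-iodo-5,6,7,8-tetramethoxy-4H-chromen-4-one, via chromen-2-ylzinc chloride 12 (not isolated)
Conditions: TMPZnCl·LiCl, THF, 25 °C; I2, THF, 0 °C; aq Na2S2O3
Reagents that add atoms: iodine, II; TMPZnCl·LiCl, CC1(C)CCCC(C)(C)N1[Zn]Cl.[Li+].[Cl-] (zinc and chloride of 12 only)
Why: Deprotonative zincation by the hindered amide base occurs at C2–H, the only acidic ring hydrogen (C3 carries the benzyloxy group and ring A has no hydrogen), the mild zinc amide does not add to the pyranone, and iodolysis of the C–Zn bond gives the 2-iodide.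

Step 6
Reactants: 13 3-(benzyloxy)-2-iodo-5,6,7,8-tetramethoxy-4H-chromen-4-one; 14 ethynyltrimethylsilane
Product: 15 3-(benzyloxy)-5,6,7,8-tetramethoxy-2-[(trimethylsilyl)ethynyl]-4H-chromen-4-one
Conditions: PdCl2(PPh3)2 (3 mol %), CuI (5 mol %), Et3N, THF, rt
Reagents that add atoms: none
Why: Sonogashira coupling: the 2-iodochromone is a vinylogous acyl iodide that adds readily to zerovalent palladium, and the copper acetylide of 14 then transfers the alkynyl group to C2 at room temperature.

Step 7
Reactants: 15 3-(benzyloxy)-5,6,7,8-tetramethoxy-2-[(trimethylsilyl)ethynyl]-4H-chromen-4-one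
Product: 16 3-(benzyloxy)-2-ethynyl-5,6,7,8-tetramethoxy-4H-chromen-4-one
Conditions: TBAF, AcOH, THF, 0 °C
Reagents that add atoms: none
Why: Fluoride-induced protodesilylation of the C(sp)–Si bond, buffered with acetic acid so that no basic nucleophile can add to the electron-poor enynone, frees the terminal alkyne.

Step 8
Reactants: 16 3-(benzyloxy)-2-ethynyl-5,6,7,8-tetramethoxy-4H-chromen-4-one; 17 (E)-1-methoxy-3-(trimethylsilyloxy)buta-1,3-diene
Product: 20 3-(benzyloxy)-2-(4-hydroxyphenyl)-5,6,7,8-tetramethoxy-4H-chromen-4-one, via cyclohexadiene cycloadduct 18 (not isolated), via aryl trimethylsilyl ether 19 (not isolated)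
Conditions: 17 (4 equiv), PhMe, 110 °C, sealed tube; then 1 M HCl, THF, rt
Reagents that add atoms: none
Why: In a thermal normal-electron-demand Diels–Alder reaction the HOMO of the 1,3-dioxygenated diene combines with the LUMO of the alkyne, lowered by conjugation through C2=C3 to the C4 carbonyl, to give the 1,4-cyclohexadiene 18, which should lose methanol across C6'/C3' to the aryl silyl ether 19 and be desilylated by the dilute acid. The closest known reaction type is the benzannulation of 1-alkoxy-3-silyloxybutadienes with acetylenic esters and ketones to para-hydroxyaryl carbonyl compounds. Ring B closes by an intermolecular [4+2] cycloaddition that brings four carbons (C3'–C6') from the diene and two (C1', C2') from the alkyne. The only stereocenter, C6' of 18, is formed racemic and is erased on aromatisation, so nothing has to be controlled. The regioselectivity that is needed follows from polarity: the terminal alkyne carbon C2' is the electrophilic end of the C4=O/C3=C2/C1'≡C2' chain and bonds to the nucleophilic CH2 terminus of the diene, which places the silyloxy carbon para to C1'. The alkyne is preferred over the pyranone double bond because the tetrasubstituted, oxygen-flanked C2=C3 bond is too hindered and too electron-rich to serve as dienophile.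

Step 9
Reactants: 20 3-(benzyloxy)-2-(4-hydroxyphenyl)-5,6,7,8-tetramethoxy-4H-chromen-4-one
Product: 21 3-(benzyloxy)-5,6,7,8-tetramethoxy-2-(4-methoxyphenyl)-4H-chromen-4-one
Conditions: MeI, K2CO3, acetone, 50 °C
Reagents that add atoms: iodomethane, CI
Why: Williamson ether synthesis on the only free hydroxyl group, the 4'-phenol, with carbonate as base gives the anisole ring of the target.

Step 10
Reactants: 21 3-(benzyloxy)-5,6,7,8-tetramethoxy-2-(4-methoxyphenyl)-4H-chromen-4-one
Product: 22 3,5-dihydroxy-6,7,8-trimethoxy-2-(4-methoxyphenyl)-4H-chromen-4-one (3,5-dihydroxy-6,7,8,4'-tetramethoxyflavone)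
Conditions: BCl3, C6HMe5, CH2Cl2, −78 → 0 °C; aq NaHCO3, MeOH
Reagents that add atoms: none
Why: Lewis-acid dealkylation: BCl3 bound to the C4 carbonyl cleaves the peri 5-O-methyl group through a six-membered boron chelate and ionises the benzyl ether at O3, whose cation is trapped by pentamethylbenzene, while the 6-, 7-, 8- and 4'-methoxy groups, which cannot chelate, should survive at low temperature.

Compound list
1 | 1,2,3,4-tetramethoxybenzene | COc1ccc(OC)c(OC)c1OC | starting material
2 | (2,3,4,5-tetramethoxyphenyl)lithium | [Li]c1cc(OC)c(OC)c(OC)c1OC | intermediate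
3 | lithium trimethoxy(2,3,4,5-tetramethoxyphenyl)borate | [Li+].CO[B-](OC)(OC)c1cc(OC)c(OC)c(OC)c1OC | intermediate
4 | 2,3,4,5-tetramethoxyphenol | COc1cc(O)c(OC)c(OC)c1OC | intermediate
5 | 1-(methoxymethoxy)-2,3,4,5-tetramethoxybenzene | COCOc1cc(OC)c(OC)c(OC)c1OC | intermediate
6 | 2-(benzyloxy)-N-methoxy-N-methylacetamide | CON(C)C(=O)COCc1ccccc1 | starting material
7 | [2-(methoxymethoxy)-3,4,5,6-tetramethoxyphenyl]lithium | [Li]c1c(OCOC)c(OC)c(OC)c(OC)c1OC | intermediate
8 | 2-(benzyloxy)-1-[2-(methoxymethoxy)-3,4,5,6-tetramethoxyphenyl]ethan-1-one | COCOc1c(OC)c(OC)c(OC)c(OC)c1C(=O)COCc1ccccc1 | intermediate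
9 | 2-(benzyloxy)-3-(dimethylamino)-1-[2-(methoxymethoxy)-3,4,5,6-tetramethoxyphenyl]prop-2-en-1-one (alkene geometry not defined; either isomer cyclises) | COCOc1c(OC)c(OC)c(OC)c(OC)c1C(=O)C(OCc1ccccc1)=CN(C)C | intermediate
10 | 2-(benzyloxy)-3-(dimethylamino)-1-(2-hydroxy-3,4,5,6-tetramethoxyphenyl)prop-2-en-1-one (alkene geometry not defined) | CN(C)C=C(OCc1ccccc1)C(=O)c1c(O)c(OC)c(OC)c(OC)c1OC | intermediate
11 | 3-(benzyloxy)-5,6,7,8-tetramethoxy-4H-chromen-4-one | O=c1c(OCc2ccccc2)coc2c(OC)c(OC)c(OC)c(OC)c12 | intermediate
12 | [3-(benzyloxy)-5,6,7,8-tetramethoxy-4-oxo-4H-chromen-2-yl]zinc chloride | Cl[Zn]c1oc2c(OC)c(OC)c(OC)c(OC)c2c(=O)c1OCc1ccccc1 | intermediate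
13 | 3-(benzyloxy)-2-iodo-5,6,7,8-tetramethoxy-4H-chromen-4-one | Ic1oc2c(OC)c(OC)c(OC)c(OC)c2c(=O)c1OCc1ccccc1 | intermediate
14 | ethynyltrimethylsilane | C#C[Si](C)(C)C | starting material
15 | 3-(benzyloxy)-5,6,7,8-tetramethoxy-2-[(trimethylsilyl)ethynyl]-4H-chromen-4-one | C[Si](C)(C)C#Cc1oc2c(OC)c(OC)c(OC)c(OC)c2c(=O)c1OCc1ccccc1 | intermediate
16 | 3-(benzyloxy)-2-ethynyl-5,6,7,8-tetramethoxy-4H-chromen-4-one | C#Cc1oc2c(OC)c(OC)c(OC)c(OC)c2c(=O)c1OCc1ccccc1 | intermediate
17 | (E)-1-methoxy-3-(trimethylsilyloxy)buta-1,3-diene | CO/C=C/C(=C)O[Si](C)(C)C | starting material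
18 | 3-(benzyloxy)-5,6,7,8-tetramethoxy-2-[6-methoxy-4-(trimethylsilyloxy)cyclohexa-1,4-dien-1-yl]-4H-chromen-4-one (racemic at the methoxy-bearing carbon) | COC1C=C(O[Si](C)(C)C)CC=C1c1oc2c(OC)c(OC)c(OC)c(OC)c2c(=O)c1OCc1ccccc1 | intermediate
19 | 3-(benzyloxy)-5,6,7,8-tetramethoxy-2-[4-(trimethylsilyloxy)phenyl]-4H-chromen-4-one | C[Si](C)(C)Oc1ccc(cc1)-c1oc2c(OC)c(OC)c(OC)c(OC)c2c(=O)c1OCc1ccccc1 | intermediate
20 | 3-(benzyloxy)-2-(4-hydroxyphenyl)-5,6,7,8-tetramethoxy-4H-chromen-4-one | Oc1ccc(-c2oc3c(OC)c(OC)c(OC)c(OC)c3c(=O)c2OCc2ccccc2)cc1 | intermediate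
21 | 3-(benzyloxy)-5,6,7,8-tetramethoxy-2-(4-methoxyphenyl)-4H-chromen-4-one | COc1ccc(-c2oc3c(OC)c(OC)c(OC)c(OC)c3c(=O)c2OCc2ccccc2)cc1 | intermediate
22 | 3,5-dihydroxy-6,7,8-trimethoxy-2-(4-methoxyphenyl)-4H-chromen-4-one | COc1ccc(-c2oc3c(OC)c(OC)c(OC)c(O)c3c(=O)c2O)cc1 | target

Total step count: 10
Longest linear sequence: 10 steps (1 to 22); 6, 14 and 17 are purchased.

Steps most likely to fail

Step 8. The cycloaddition may be slower than the thermal decay of the diene, because the alkyne is activated only through the C2=C3 bond. Desilylated diene, or an open Michael-type adduct that does not close, would then build up in place of ring B. Fallback: setting out from iodide 13, a Suzuki–Miyaura coupling with (4-hydroxyphenyl)boronic acid (Pd(PPh3)4, K2CO3, dioxane/H2O, 80 °C) should form the C2–C1' bond directly from a ready-made ring B. It comes back to the route at phenol 20 and makes no new intermediate.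

Step 5. The amide base may add to C2 and open the pyranone instead of removing the C2 hydrogen, or zincation may stall beside the 3-benzyloxy group. Fallback: setting out from chromone 11, the ring is made electrophilic at C2 and no base touches it. TMSOTf in CH2Cl2 should silylate the carbonyl oxygen to give 3-(benzyloxy)-5,6,7,8-tetramethoxy-4-(trimethylsilyloxy)chromenylium triflate F1. CuI (catalytic), i-Pr2NEt and alkyne 14 should then add the copper acetylide at C2 to give the racemic 2-alkynyl-4-(trimethylsilyloxy)-2H-chromene F2. DDQ in the same flask should abstract the C2 hydride of F2, and loss of the silyl group restores the chromone. The sequence comes back to the route at silyl alkyne 15.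

Step 10. Cleavage of the 5-O-methyl group may stall once boron is bound between the freed 3-oxygen and the carbonyl, or cleavage may run on to the 6-methoxy group on longer exposure. Fallback: setting out from 21, the two dealkylations are separated. Hydrogenolysis (H2, Pd/C, EtOAc, rt) should remove only the benzyl group and give 3-hydroxy-5,6,7,8-tetramethoxy-2-(4-methoxyphenyl)-4H-chromen-4-one F3. AlCl3 in MeCN should then cleave only the chelated peri 5-O-methyl group, and the sequence comes back to the route at target 22.

Further compounds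
F0 | step 8 | none | none
F1 | step 5 | 3-(benzyloxy)-5,6,7,8-tetramethoxy-4-(trimethylsilyloxy)chromenylium trifluoromethanesulfonate | C[Si](C)(C)Oc1c(OCc2ccccc2)c[o+]c2c(OC)c(OC)c(OC)c(OC)c12.[O-]S(=O)(=O)C(F)(F)F
F2 | step 5 | 3-(benzyloxy)-5,6,7,8-tetramethoxy-4-(trimethylsilyloxy)-2-[(trimethylsilyl)ethynyl]-2H-chromene (racemic) | C[Si](C)(C)C#CC1Oc2c(OC)c(OC)c(OC)c(OC)c2C(O[Si](C)(C)C)=C1OCc1ccccc1
F3 | step 10 | 3-hydroxy-5,6,7,8-tetramethoxy-2-(4-methoxyphenyl)-4H-chromen-4-one | COc1ccc(-c2oc3c(OC)c(OC)c(OC)c(OC)c3c(=O)c2O)cc1
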